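**Retrosynthetic overview** (numbers are assigned in the forward route below)
1. Target ⇐ LiAlH4 opening of a cis-fused 3,6-diaryl-furo[3,4-c]furan-1-one: the lactone C=O becomes the CH2OH, the lactone C–O carbon becomes the (R)-carbinol, and the phenol pivalates are removed in the same operation.
2. Key disconnection: the ArCH(O)–C4 bond of that lactone. A Sm(II) ketyl radical from O-pivaloylvanillin adds to C4 of a methyl (R)-2-aryl-2,5-dihydrofuran-3-carboxylate, and in-situ lactonisation fixes the three remaining stereocentres.
3. Dihydrofuran ester ⇐ ring-closing metathesis ⇐ O-allyl ether ⇐ asymmetric Morita–Baylis–Hillman adduct of O-pivaloylvanillin and methyl acrylate.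
4. O-Pivaloylvanillin (source of both aryl units) ⇐ vanillin ⇐ guaiacol + glyoxylic acid ⇐ catechol + MeI.
5. Ring order: 2,5-dihydrofuran first (RCM), γ-lactone second (radical addition/lactonisation); the lactone is opened at the end and the oxolane remains.

Assumption: the SMILES is taken as definitive, i.e. a (2S,3R,4R)-oxolane (2-aryl/3-CH2OH trans, 3-CH2OH/4-CH(OH)Ar cis) with an (R)-carbinol.

Ar below = 3-methoxy-4-(pivaloyloxy)phenyl.

**Step 1**
Reactants: 1 catechol (benzene-1,2-diol); 2 iodomethane
Product: 3 guaiacol (2-methoxyphenol)
Conditions: MeI (1.0 equiv), K2CO3 (1.0 equiv), acetone, reflux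
Reagents that add atoms: iodomethane, CI
Why: Williamson mono-O-methylation with limiting MeI/base gives mainly the mono-ether, which is separated from catechol and veratrole by base extraction/distillation; no stereocentre.

**Step 2**
Reactants: 3 guaiacol; 4 glyoxylic acid
Product: 5 vanillin (4-hydroxy-3-methoxybenzaldehyde)
Conditions: OHC–CO2H, aq NaOH, 30 °C; then cat. CuSO4, air, aq NaOH, 95 °C; H3O+ (one pot)
Reagents that add atoms: glyoxylic acid, O=CC(=O)O (supplies the CHO carbon; its CO2H is lost as CO2)
Why: para-selective hydroxyalkylation of the phenoxide by glyoxylate followed by oxidative decarboxylation of the mandelate (the guaiacol–glyoxylic acid vanillin process); no stereocentre.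

**Step 3**
Reactants: 5 vanillin; 6 pivaloyl chloride
Product: 7 4-formyl-2-methoxyphenyl pivalate
Conditions: PivCl, Et3N, DMAP (cat.), CH2Cl2, 0 °C → rt
Reagents that add atoms: pivaloyl chloride, CC(C)(C)C(=O)Cl
Why: phenol acylation; the pivalate makes the aldehyde more electrophilic and more easily reduced, makes the later benzylic C–O bonds less ionisable, and is removed by LiAlH4 in the last step.

**Step 4**
Reactants: 7; 8 methyl acrylate
Product: 9 methyl (R)-2-{hydroxy[3-methoxy-4-(pivaloyloxy)phenyl]methyl}prop-2-enoate
Conditions: methyl acrylate (3 equiv), amino-acid-derived chiral phosphine–thiourea (10 mol %, enantiomer giving the R-carbinol), THF, rt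
Reagents that add atoms: methyl acrylate, C=CC(=O)OC
Why: asymmetric Morita–Baylis–Hillman reaction in which the phosphonium enolate adds to the thiourea-bound aldehyde on one face, setting the benzylic carbinol as R (moderate ee expected; upgraded by recrystallising 13).

**Step 5**
Reactants: 9; 10 allyl bromide
Product: 11 methyl (R)-2-{(allyloxy)[3-methoxy-4-(pivaloyloxy)phenyl]methyl}prop-2-enoate
Conditions: allyl bromide (5 equiv), Ag2O (2 equiv), 4 Å MS, CH2Cl2, rt, dark
Reagents that add atoms: allyl bromide, C=CCBr
Why: silver-oxide-mediated (Purdie-type) O-alkylation under non-basic conditions avoids retro-MBH and SN2′ pathways and leaves the stereocentre untouched.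

**Step 6**
Reactants: 11
Product: 12 methyl (R)-2-[3-methoxy-4-(pivaloyloxy)phenyl]-2,5-dihydrofuran-3-carboxylate
Conditions: Grubbs II (5 mol %), 1,4-benzoquinone (10 mol %), CH2Cl2 (0.02 M), 40 °C
Reagents that add atoms: none (ethylene is lost)
Why: ring-closing metathesis between the allyl ether and the acrylate 1,1-disubstituted alkene forms the dihydrofuran, with benzoquinone suppressing Ru–H alkene migration; the stereocentre is retained.

**Step 7 (key step)**
Reactants: 12; 7 (second use)
Product: 13 (3R,3aR,6S,6aS)-3,6-bis[3-methoxy-4-(pivaloyloxy)phenyl]tetrahydro-1H,3H-furo[3,4-c]furan-1-one (cis-fused; 6-aryl exo, 3-aryl endo)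
Conditions: SmI2 (3 equiv), t-BuOH (2 equiv), THF, −78 → −20 °C, slow addition of 7 (1.5 equiv); aq NH4Cl
Reagents that add atoms: none beyond reactant 7, COc1cc(C=O)ccc1OC(=O)C(C)(C)C (SmI2/t-BuOH supply only electrons and H)
Why: Proposed new method: an intermolecular SmI2 ketyl–olefin coupling/lactonisation, closest precedent being SmI2-mediated aldehyde + crotonate couplings that give cis-β,γ-disubstituted γ-butyrolactones, here extended to an aryl aldehyde and a cyclic α,β-disubstituted enoate — Sm(II) reduces 7 to a Sm(III)-bound ketyl radical that adds to C4 of 12 anti to the C2 aryl through an ester-chelated transition state placing the new aryl cis to the ring CH2 (3R,3aR), the α-ester radical is reduced to the samarium enolate and protonated, and the samarium alkoxide can lactonise only with a cis ring fusion (6aS), while slow addition of 7 keeps ketyl concentration low to suppress pinacol coupling.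

**Step 8**
Reactants: 13
Product: 14 4-[(2S,3R,4R)-4-[(R)-hydroxy(4-hydroxy-3-methoxyphenyl)methyl]-3-(hydroxymethyl)oxolan-2-yl]-2-methoxyphenol
Conditions: LiAlH4 (6 equiv), THF, 0 °C → rt; Rochelle salt work-up at pH ≈ 7
Reagents that add atoms: none (hydride only)
Why: LiAlH4 reduction of the lactone gives the primary alcohol and the benzylic carbinol without breaking any bond to a stereocentre and cleaves both aryl pivalates in the same operation; neutral work-up avoids acid-promoted cyclisation to the furofuran.

**Compound list**
1 | catechol | Oc1ccccc1O | starting material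
2 | iodomethane | CI | starting material
3 | guaiacol | COc1ccccc1O | intermediate
4 | glyoxylic acid | O=CC(=O)O | starting material
5 | vanillin | COc1cc(C=O)ccc1O | intermediate
6 | pivaloyl chloride | CC(C)(C)C(=O)Cl | starting material (protecting-group reagent)
7 | 4-formyl-2-methoxyphenyl pivalate | COc1cc(C=O)ccc1OC(=O)C(C)(C)C | intermediate
8 | methyl acrylate | C=CC(=O)OC | starting material
9 | methyl (R)-2-{hydroxy[3-methoxy-4-(pivaloyloxy)phenyl]methyl}prop-2-enoate | COc1cc([C@@H](O)C(=C)C(=O)OC)ccc1OC(=O)C(C)(C)C | intermediate
10 | allyl bromide | C=CCBr | starting material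
11 | methyl (R)-2-{(allyloxy)[3-methoxy-4-(pivaloyloxy)phenyl]methyl}prop-2-enoate | COc1cc([C@@H](OCC=C)C(=C)C(=O)OC)ccc1OC(=O)C(C)(C)C | intermediate
12 | methyl (R)-2-[3-methoxy-4-(pivaloyloxy)phenyl]-2,5-dihydrofuran-3-carboxylate | COc1cc([C@H]2OCC=C2C(=O)OC)ccc1OC(=O)C(C)(C)C | intermediate
13 | (3R,3aR,6S,6aS)-3,6-bis[3-methoxy-4-(pivaloyloxy)phenyl]tetrahydro-1H,3H-furo[3,4-c]furan-1-one | COc1cc([C@H]2OC[C@H]([C@@H](O3)c4ccc(OC(=O)C(C)(C)C)c(OC)c4)[C@@H]2C3=O)ccc1OC(=O)C(C)(C)C | intermediate
14 | 4-[(2S,3R,4R)-4-[(R)-hydroxy(4-hydroxy-3-methoxyphenyl)methyl]-3-(hydroxymethyl)oxolan-2-yl]-2-methoxyphenol | COc1cc([C@H]2OC[C@H]([C@@H](O)c3ccc(O)c(OC)c3)[C@@H]2CO)ccc1O | target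

**Totals**
Total steps: 8. Longest linear sequence: 8 (1 → 3 → 5 → 7 → 9 → 11 → 12 → 13 → 14; aldehyde 7 re-enters at step 7).

**Steps most likely to fail, with fallbacks**
1. Step 7. Risks: pinacol dimerisation of 7, slow addition to the trisubstituted enoate, wrong endo/exo outcome at C3, poor facial selectivity, and base-induced isomerisation of 12. Fallback: separate C–C bond formation from carbinol control — acyl-radical Giese addition of 7 to 12 (decatungstate HAT photocatalysis) to give the 4-aroyl ester, then a chelation- or Felkin-controlled ketone reduction chosen to give the 3R carbinol, with lactonisation to 13.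
2. Step 4. Risks: low ee or conversion in the asymmetric MBH. Fallback: racemic DABCO MBH, conversion to the Boc carbonate, then cinchona-alkaloid Lewis-base-catalysed asymmetric SN2′/SN2′ allylic etherification with allyl alcohol to give 11 directly (replacing steps 4–5).
3. Step 5. Risks: sluggish O-allylation of the hindered, base-sensitive MBH alcohol. Fallback: drop allylation/RCM — amine-catalysed α-hydroxyalkylation of methyl buta-2,3-dienoate with 7, lipase resolution of the α-allenol, then Ag(I)- or Au(I)-catalysed 5-endo cycloisomerisation to 12.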